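**Retrosynthetic overview**

1. The target is an acyclic (2R,3R)-succinic half ester (chain: C-1 = free CO2H, C-2 = CH–ring A, C-3 = CH–CO2Me, C-4 = CH2–ring B; ring A = 4-hydroxyphenyl, ring B = 3-hydroxy-4-prenylphenyl). The C-4–ring B bond is cut first: ring B arrives as an aryl iodide and C-4 as the unfunctionalised CH3 of a 2-aryl-3-methylsuccinic acid (carboxylate-directed β-C(sp3)–H arylation).
2. Enabling feature: C-4 is β to the carbonyl carbon of the C-3 carboxyl (O–C(=O)–C-3–C-4), so that carboxylate can deliver palladium to a C-4–H bond through a five-membered palladacycle (Pd, O, carbonyl C, C-3, C-4). C-4 is the only CH3 of the precursor, and the C-1 carboxyl is masked as a non-directing N-acyloxazolidinone.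
3. The C-2–C-3 bond and both stereocenters are made before the key step: C-2 by the (R)-4-benzyloxazolidinone enolate, C-3 by SN2 inversion of benzyl (R)-lactate triflate.
4. Ring B iodide from 5-bromo-2-iodophenol (I → prenyl, then Br → I). End game: methyl ester formation, auxiliary hydrolysis, desilylation.
5. No ring is formed in the route: rings A and B are bought as benzene derivatives and the oxazolidinone ring is a bought auxiliary that is split off again.

Key step: step 9

Assumption: the given SMILES is read as the (2R,3R) erythro isomer; the two phenols are carried as triisopropylsilyl ethers because the enolate, organometallic and palladium steps would not tolerate free ArOH, and benzyl (R)-lactate and 5-bromo-2-iodophenol are taken as catalogue compounds.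

**Route**

Step 1
Reactants: 1 4-hydroxyphenylacetic acid
Product: 3 2-[4-(triisopropylsilyloxy)phenyl]acetic acid, via bis-silylated acid 2 (not isolated)
Conditions: TIPSCl (2.2 equiv), imidazole, DMF, rt; then 1 M HCl, THF, rt
Reagents that add atoms: triisopropylsilyl chloride, CC(C)[Si](Cl)(C(C)C)C(C)C
Why: Imidazole-promoted silylation covers both acidic OH groups and the far more labile silyl ester is then hydrolysed selectively, leaving the aryl silyl ether (standard phenol protection).

Step 2
Reactants: 3 2-[4-(triisopropylsilyloxy)phenyl]acetic acid; 4 (R)-4-benzyl-1,3-oxazolidin-2-one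
Product: 6 (4R)-4-benzyl-3-{2-[4-(triisopropylsilyloxy)phenyl]acetyl}-1,3-oxazolidin-2-one, via mixed pivalic anhydride 5 (not isolated)
Conditions: t-BuCOCl, Et3N, THF, −20 °C; then 4, LiCl, −20 °C → rt
Reagents that add atoms: none
Why: Mixed-anhydride N-acylation of the oxazolidinone (LiCl/Et3N variant) needs no strong base and installs the auxiliary that will control the aryl-bearing stereocenter.

Step 3
Reactants: 7 benzyl (R)-lactate
Product: 8 benzyl (2R)-2-[(trifluoromethylsulfonyl)oxy]propanoate
Conditions: Tf2O, 2,6-lutidine, CH2Cl2, −78 → 0 °C; short silica plug, used at once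
Reagents that add atoms: triflic anhydride, O=S(=O)(OS(=O)(=O)C(F)(F)F)C(F)(F)F
Why: O-Triflation of an α-hydroxy ester with a hindered pyridine base takes place at oxygen with retention, so the (R)-triflate is obtained.

Step 4
Reactants: 6 (4R)-4-benzyl-3-{2-[4-(triisopropylsilyloxy)phenyl]acetyl}-1,3-oxazolidin-2-one; 8 benzyl (2R)-2-[(trifluoromethylsulfonyl)oxy]propanoate
Product: 10 benzyl (2R,3R)-4-[(4R)-4-benzyl-2-oxo-1,3-oxazolidin-3-yl]-2-methyl-4-oxo-3-[4-(triisopropylsilyloxy)phenyl]butanoate, via sodium enolate 9 (not isolated)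
Conditions: NaN(SiMe3)2, THF, −78 °C; then 8, −78 → −40 °C
Reagents that add atoms: none
Why: The chelated sodium (Z)-enolate is shielded on one face by the benzyl group of the (R)-auxiliary and displaces the secondary triflate by SN2 with inversion (oxazolidinone enolate alkylation with an α-triflyloxy ester, a known entry to 2,3-disubstituted succinates), so the aryl-bearing carbon is set (R) by the auxiliary and the methyl-bearing carbon (R) by inversion of the lactate center.

Step 5
Reactants: 10 benzyl (2R,3R)-4-[(4R)-4-benzyl-2-oxo-1,3-oxazolidin-3-yl]-2-methyl-4-oxo-3-[4-(triisopropylsilyloxy)phenyl]butanoate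
Product: 11 (2R,3R)-4-[(4R)-4-benzyl-2-oxo-1,3-oxazolidin-3-yl]-2-methyl-4-oxo-3-[4-(triisopropylsilyloxy)phenyl]butanoic acid
Conditions: H2 (1 atm), 10% Pd/C, EtOAc, rt
Reagents that add atoms: none
Why: Hydrogenolysis of the benzyl ester is neutral, leaves imide, silyl ether and both stereocenters untouched, and is placed before the prenyl group enters the molecule.

Step 6
Reactants: 12 5-bromo-2-iodophenol
Product: 13 (5-bromo-2-iodophenoxy)triisopropylsilane
Conditions: TIPSCl, imidazole, DMF, rt
Reagents that add atoms: triisopropylsilyl chloride, CC(C)[Si](Cl)(C(C)C)C(C)C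
Why: Standard phenol silylation, in which the bulky triisopropylsilyl group also slows oxygen-to-carbon silyl migration in the ortho-metalated species of the next step.

Step 7
Reactants: 13 (5-bromo-2-iodophenoxy)triisopropylsilane; 14 prenyl bromide (1-bromo-3-methylbut-2-ene)
Product: 16 [5-bromo-2-(3-methylbut-2-en-1-yl)phenoxy]triisopropylsilane, via arylmagnesium chloride 15 (not isolated)
Conditions: i-PrMgCl·LiCl, THF, −30 °C; then CuI (10 mol %), 14, −30 → 0 °C
Reagents that add atoms: none
Why: Iodine–magnesium exchange is much faster at C–I than at C–Br, and the arylmagnesium then substitutes prenyl bromide at its unhindered CH2 terminus under CuI catalysis (copper-catalysed Grignard allylation).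

Step 8
Reactants: 16 [5-bromo-2-(3-methylbut-2-en-1-yl)phenoxy]triisopropylsilane
Product: 18 [5-iodo-2-(3-methylbut-2-en-1-yl)phenoxy]triisopropylsilane, via aryllithium 17 (not isolated)
Conditions: n-BuLi, THF, −78 °C; then I2, −78 → 0 °C
Reagents that add atoms: iodine, II
Why: Bromine–lithium exchange at −78 °C and iodine quench give the aryl iodide needed for the C–H arylation, and the aryllithium sits meta to the silyloxy group so that no silyl migration can occur.

Step 9
Reactants: 11 (2R,3R)-4-[(4R)-4-benzyl-2-oxo-1,3-oxazolidin-3-yl]-2-methyl-4-oxo-3-[4-(triisopropylsilyloxy)phenyl]butanoic acid; 18 [5-iodo-2-(3-methylbut-2-en-1-yl)phenoxy]triisopropylsilane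
Product: 19 (2R,3R)-4-[(4R)-4-benzyl-2-oxo-1,3-oxazolidin-3-yl]-2-{[4-(3-methylbut-2-en-1-yl)-3-(triisopropylsilyloxy)phenyl]methyl}-4-oxo-3-[4-(triisopropylsilyloxy)phenyl]butanoic acid
Conditions: Pd(OAc)2 (10 mol %), N-acetylglycine (20 mol %), Ag2CO3 (1 equiv), K2HPO4 (1 equiv), 18 (1.5 equiv), (CF3)2CHOH, 90 °C
Reagents that add atoms: none
Why: The potassium carboxylate of 11 binds divalent palladium through one oxygen, N-acetylglycine-assisted concerted metalation–deprotonation of the methyl group on C-2 gives a five-membered palladacycle (Pd, O, C-1, C-2, CH2), oxidative addition of iodide 18 gives a tetravalent palladium aryl, and C(sp3)–C(sp2) reductive elimination forms the CH2–aryl bond while Ag2CO3 removes iodide as AgI so that divalent palladium turns over. The closest known reaction type is the ligand-enabled, carboxylate-directed β-C(sp3)–H arylation of α-branched free aliphatic acids and N-protected alanine with aryl iodides. No ring is closed in the product (the palladacycle is transient) and no stereocenter is created: the C-2–H bond is not broken when the methyl C–H is cleaved, and the C-3–H bond of the imide is held out of alignment with its carbonyl by allylic 1,3-strain and meets only weak bases in the acidic fluoroalcohol. The step needs site selectivity for the methyl C–H over the ortho C–H bonds of ring A and the C-3 methine, which is secured because only the methyl group reaches palladium through a five-membered ring (ring A would need a seven-membered palladacycle) and the second carboxyl is masked as the non-directing imide. It also needs mono-arylation and tolerance of the prenyl group, which should follow because the new benzylic CH2 is a hindered secondary C–H, iodide 18 has no ortho substituent, and the divalent/tetravalent palladium cycle generates neither a palladium hydride nor zerovalent palladium that could engage the trisubstituted alkene.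

Step 10
Reactants: 19 (2R,3R)-4-[(4R)-4-benzyl-2-oxo-1,3-oxazolidin-3-yl]-2-{[4-(3-methylbut-2-en-1-yl)-3-(triisopropylsilyloxy)phenyl]methyl}-4-oxo-3-[4-(triisopropylsilyloxy)phenyl]butanoic acid
Product: 20 methyl (2R,3R)-4-[(4R)-4-benzyl-2-oxo-1,3-oxazolidin-3-yl]-2-{[4-(3-methylbut-2-en-1-yl)-3-(triisopropylsilyloxy)phenyl]methyl}-4-oxo-3-[4-(triisopropylsilyloxy)phenyl]butanoate
Conditions: TMSCHN2, PhMe/MeOH (4:1), 0 °C → rt
Reagents that add atoms: (trimethylsilyl)diazomethane, C[Si](C)(C)C=[N+]=[N-]
Why: Diazoalkane O-methylation of the carboxylic acid is neutral and fast and does not touch the imide, the silyl ethers, the alkene or the two α-stereocenters.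

Step 11
Reactants: 20 methyl (2R,3R)-4-[(4R)-4-benzyl-2-oxo-1,3-oxazolidin-3-yl]-2-{[4-(3-methylbut-2-en-1-yl)-3-(triisopropylsilyloxy)phenyl]methyl}-4-oxo-3-[4-(triisopropylsilyloxy)phenyl]butanoate
Product: 22 (2R,3R)-3-(methoxycarbonyl)-4-[4-(3-methylbut-2-en-1-yl)-3-(triisopropylsilyloxy)phenyl]-2-[4-(triisopropylsilyloxy)phenyl]butanoic acid, via lithium percarboxylate 21 (not isolated)
Conditions: LiOH, H2O2, THF/H2O (3:1), 0 °C; then aq. Na2SO3; then 1 M HCl to pH 3
Reagents that add atoms: hydrogen peroxide, OO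
Why: Hydroperoxide attacks the exocyclic imide carbonyl far faster than the hindered methyl ester (standard oxazolidinone auxiliary cleavage), and the percarboxylate is reduced with sulfite before acidification so that the prenyl alkene never meets a free peracid.

Step 12
Reactants: 22 (2R,3R)-3-(methoxycarbonyl)-4-[4-(3-methylbut-2-en-1-yl)-3-(triisopropylsilyloxy)phenyl]-2-[4-(triisopropylsilyloxy)phenyl]butanoic acid
Product: 23 (2R,3R)-2-(4-hydroxyphenyl)-4-[3-hydroxy-4-(3-methylbut-2-en-1-yl)phenyl]-3-(methoxycarbonyl)butanoic acid (CNP0437978.2)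
Conditions: n-Bu4NF, AcOH, THF, 0 °C → rt
Reagents that add atoms: none
Why: Fluoride cleaves both aryl silyl ethers at low temperature, and the AcOH buffer keeps the medium non-basic and free of strong acid, so the methyl ester, the two α-stereocenters and the ortho-prenyl phenol (prone to acid-induced chroman formation) should survive.

**Compound list**

1 | 4-hydroxyphenylacetic acid | OC(=O)Cc1ccc(O)cc1 | starting material
2 | triisopropylsilyl 2-[4-(triisopropylsilyloxy)phenyl]acetate | CC(C)[Si](OC(=O)Cc1ccc(O[Si](C(C)C)(C(C)C)C(C)C)cc1)(C(C)C)C(C)C | intermediate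
3 | 2-[4-(triisopropylsilyloxy)phenyl]acetic acid | OC(=O)Cc1ccc(O[Si](C(C)C)(C(C)C)C(C)C)cc1 | intermediate
4 | (R)-4-benzyl-1,3-oxazolidin-2-one | O=C1N[C@H](Cc2ccccc2)CO1 | starting material
5 | pivalic 2-[4-(triisopropylsilyloxy)phenyl]acetic anhydride | CC(C)(C)C(=O)OC(=O)Cc1ccc(O[Si](C(C)C)(C(C)C)C(C)C)cc1 | intermediate
6 | (4R)-4-benzyl-3-{2-[4-(triisopropylsilyloxy)phenyl]acetyl}-1,3-oxazolidin-2-one | O=C(Cc1ccc(O[Si](C(C)C)(C(C)C)C(C)C)cc1)N1C(=O)OC[C@H]1Cc1ccccc1 | intermediate
7 | benzyl (R)-lactate | C[C@@H](O)C(=O)OCc1ccccc1 | starting material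
8 | benzyl (2R)-2-[(trifluoromethylsulfonyl)oxy]propanoate | C[C@@H](OS(=O)(=O)C(F)(F)F)C(=O)OCc1ccccc1 | intermediate
9 | sodium (Z)-enolate of 6 | [Na+].[O-]/C(=C\c1ccc(O[Si](C(C)C)(C(C)C)C(C)C)cc1)N1C(=O)OC[C@H]1Cc1ccccc1 | intermediate
10 | benzyl (2R,3R)-4-[(4R)-4-benzyl-2-oxo-1,3-oxazolidin-3-yl]-2-methyl-4-oxo-3-[4-(triisopropylsilyloxy)phenyl]butanoate | O=C(OCc1ccccc1)[C@H](C)[C@@H](C(=O)N1C(=O)OC[C@H]1Cc1ccccc1)c1ccc(O[Si](C(C)C)(C(C)C)C(C)C)cc1 | intermediate
11 | (2R,3R)-4-[(4R)-4-benzyl-2-oxo-1,3-oxazolidin-3-yl]-2-methyl-4-oxo-3-[4-(triisopropylsilyloxy)phenyl]butanoic acid | OC(=O)[C@H](C)[C@@H](C(=O)N1C(=O)OC[C@H]1Cc1ccccc1)c1ccc(O[Si](C(C)C)(C(C)C)C(C)C)cc1 | intermediate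
12 | 5-bromo-2-iodophenol | Oc1cc(Br)ccc1I | starting material
13 | (5-bromo-2-iodophenoxy)triisopropylsilane | CC(C)[Si](Oc1cc(Br)ccc1I)(C(C)C)C(C)C | intermediate
14 | prenyl bromide (1-bromo-3-methylbut-2-ene) | CC(C)=CCBr | starting material
15 | [4-bromo-2-(triisopropylsilyloxy)phenyl]magnesium chloride | CC(C)[Si](Oc1cc(Br)ccc1[Mg]Cl)(C(C)C)C(C)C | intermediate
16 | [5-bromo-2-(3-methylbut-2-en-1-yl)phenoxy]triisopropylsilane | CC(C)=CCc1ccc(Br)cc1O[Si](C(C)C)(C(C)C)C(C)C | intermediate
17 | [4-(3-methylbut-2-en-1-yl)-3-(triisopropylsilyloxy)phenyl]lithium | [Li]c1ccc(CC=C(C)C)c(O[Si](C(C)C)(C(C)C)C(C)C)c1 | intermediate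
18 | [5-iodo-2-(3-methylbut-2-en-1-yl)phenoxy]triisopropylsilane | CC(C)=CCc1ccc(I)cc1O[Si](C(C)C)(C(C)C)C(C)C | intermediate
19 | (2R,3R)-4-[(4R)-4-benzyl-2-oxo-1,3-oxazolidin-3-yl]-2-{[4-(3-methylbut-2-en-1-yl)-3-(triisopropylsilyloxy)phenyl]methyl}-4-oxo-3-[4-(triisopropylsilyloxy)phenyl]butanoic acid | OC(=O)[C@H](Cc1ccc(CC=C(C)C)c(O[Si](C(C)C)(C(C)C)C(C)C)c1)[C@@H](C(=O)N1C(=O)OC[C@H]1Cc1ccccc1)c1ccc(O[Si](C(C)C)(C(C)C)C(C)C)cc1 | intermediate
20 | methyl (2R,3R)-4-[(4R)-4-benzyl-2-oxo-1,3-oxazolidin-3-yl]-2-{[4-(3-methylbut-2-en-1-yl)-3-(triisopropylsilyloxy)phenyl]methyl}-4-oxo-3-[4-(triisopropylsilyloxy)phenyl]butanoate | COC(=O)[C@H](Cc1ccc(CC=C(C)C)c(O[Si](C(C)C)(C(C)C)C(C)C)c1)[C@@H](C(=O)N1C(=O)OC[C@H]1Cc1ccccc1)c1ccc(O[Si](C(C)C)(C(C)C)C(C)C)cc1 | intermediate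
21 | lithium (2R,3R)-3-(methoxycarbonyl)-4-[4-(3-methylbut-2-en-1-yl)-3-(triisopropylsilyloxy)phenyl]-2-[4-(triisopropylsilyloxy)phenyl]butaneperoxoate | COC(=O)[C@H](Cc1ccc(CC=C(C)C)c(O[Si](C(C)C)(C(C)C)C(C)C)c1)[C@@H](C(=O)O[O-])c1ccc(O[Si](C(C)C)(C(C)C)C(C)C)cc1.[Li+] | intermediate
22 | (2R,3R)-3-(methoxycarbonyl)-4-[4-(3-methylbut-2-en-1-yl)-3-(triisopropylsilyloxy)phenyl]-2-[4-(triisopropylsilyloxy)phenyl]butanoic acid | COC(=O)[C@H](Cc1ccc(CC=C(C)C)c(O[Si](C(C)C)(C(C)C)C(C)C)c1)[C@@H](C(=O)O)c1ccc(O[Si](C(C)C)(C(C)C)C(C)C)cc1 | intermediate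
23 | (2R,3R)-2-(4-hydroxyphenyl)-4-[3-hydroxy-4-(3-methylbut-2-en-1-yl)phenyl]-3-(methoxycarbonyl)butanoic acid | COC(=O)[C@H](Cc1ccc(CC=C(C)C)c(O)c1)[C@@H](C(=O)O)c1ccc(O)cc1 | target

**Count and risks**

Total steps: 12. Longest linear sequence: 8 steps (1, 2, 4, 5, 9, 10, 11, 12).

Steps most likely to fail:

1. Step 9. What may go wrong: competing palladation at an ortho C–H bond of ring A or a second arylation of the new CH2; slow intramolecular acyl transfer from the imide to the neighbouring carboxylate with loss of the auxiliary; epimerisation at the aryl-bearing carbon during prolonged heating with base and silver salts. Fallback (forms the C-2–C-3 bond instead of the CH2–aryl bond): it sets out from iodide 18 and imide 6 and comes back to the route at 20. Iodide 18 is converted with i-PrMgCl·LiCl (THF, 0 °C → rt) into [4-(3-methylbut-2-en-1-yl)-3-(triisopropylsilyloxy)phenyl]magnesium chloride F1. This opens commercial methyl (R)-glycidate (COC(=O)[C@H]1CO1) at its CH2 terminus under CuI catalysis (THF, −40 °C) to give methyl (2R)-2-hydroxy-3-[4-(3-methylbut-2-en-1-yl)-3-(triisopropylsilyloxy)phenyl]propanoate F2. Tf2O and 2,6-lutidine (CH2Cl2, −78 °C) convert it into methyl (2R)-3-[4-(3-methylbut-2-en-1-yl)-3-(triisopropylsilyloxy)phenyl]-2-[(trifluoromethylsulfonyl)oxy]propanoate F3. The sodium enolate 9 of imide 6 (NaN(SiMe3)2, THF, −78 °C) then displaces the triflate with inversion, exactly as in step 4, and should give methyl ester 20 directly; steps 11 and 12 follow unchanged.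

2. Step 4. What may go wrong: E2 elimination of the secondary triflate by the basic enolate, and erosion of facial selectivity or epimerisation with the stabilised arylacetyl enolate. Fallback (oxidative enolate heterocoupling in place of SN2 displacement): it sets out from imide 6 and comes back at 10. Imide 6 and commercial benzyl propionate (CCC(=O)OCc1ccccc1) are deprotonated with LiN(i-Pr)2 (THF, −78 °C) to the lithium enolate of 6 F4 and the lithium enolate of benzyl propionate F5, and the mixture is oxidised with Fe(acac)3 (−78 °C → rt). The auxiliary should control the aryl-bearing carbon; the methyl-bearing carbon is not controlled, so 10 would have to be separated by chromatography from benzyl (2S,3R)-4-[(4R)-4-benzyl-2-oxo-1,3-oxazolidin-3-yl]-2-methyl-4-oxo-3-[4-(triisopropylsilyloxy)phenyl]butanoate F6, its C-2 epimer.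

3. Step 7. What may go wrong: attack of the arylmagnesium at the dimethyl-substituted terminus of the allyl electrophile (SN2' pathway), giving the 1,1-dimethylallyl isomer. Fallback (allylation, then olefin cross-metathesis): it sets out from 13 and comes back at 16. Arylmagnesium chloride 15 is generated from 13 as in step 7 and quenched with allyl bromide (CuI cat., THF, −30 → 0 °C) to give (2-allyl-5-bromophenoxy)triisopropylsilane F7, for which no regiochemical ambiguity exists. Cross-metathesis of F7 with excess 2-methyl-2-butene (second-generation Grubbs catalyst (H2IMes)(PCy3)Cl2Ru=CHPh, CH2Cl2, 40 °C) should then give 16.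

Further compounds

F1 | step 9 | [4-(3-methylbut-2-en-1-yl)-3-(triisopropylsilyloxy)phenyl]magnesium chloride | CC(C)=CCc1ccc([Mg]Cl)cc1O[Si](C(C)C)(C(C)C)C(C)C
F2 | step 9 | methyl (2R)-2-hydroxy-3-[4-(3-methylbut-2-en-1-yl)-3-(triisopropylsilyloxy)phenyl]propanoate | COC(=O)[C@H](O)Cc1ccc(CC=C(C)C)c(O[Si](C(C)C)(C(C)C)C(C)C)c1
F3 | step 9 | methyl (2R)-3-[4-(3-methylbut-2-en-1-yl)-3-(triisopropylsilyloxy)phenyl]-2-[(trifluoromethylsulfonyl)oxy]propanoate | COC(=O)[C@H](OS(=O)(=O)C(F)(F)F)Cc1ccc(CC=C(C)C)c(O[Si](C(C)C)(C(C)C)C(C)C)c1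
F4 | step 4 | lithium (Z)-enolate of 6 | [Li+].[O-]/C(=C\c1ccc(O[Si](C(C)C)(C(C)C)C(C)C)cc1)N1C(=O)OC[C@H]1Cc1ccccc1
F5 | step 4 | lithium enolate of benzyl propionate | [Li+].[O-]/C(=C/C)OCc1ccccc1
F6 | step 4 | benzyl (2S,3R)-4-[(4R)-4-benzyl-2-oxo-1,3-oxazolidin-3-yl]-2-methyl-4-oxo-3-[4-(triisopropylsilyloxy)phenyl]butanoate | O=C(OCc1ccccc1)[C@@H](C)[C@@H](C(=O)N1C(=O)OC[C@H]1Cc1ccccc1)c1ccc(O[Si](C(C)C)(C(C)C)C(C)C)cc1
F7 | step 7 | (2-allyl-5-bromophenoxy)triisopropylsilane | C=CCc1ccc(Br)cc1O[Si](C(C)C)(C(C)C)C(C)C
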